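**Retrosynthetic overview**

1. The target is meso: a mirror plane passes through the ring oxygen O1 and the C3–C4 midpoint of the oxolane (2,3-trans, 3,4-cis, 4,5-trans). The two bonds from an aryl ipso carbon to C2 and to C5 are therefore equivalent and are cut together.
2. Key disconnection: a twofold decarboxylative C(sp3)–C(sp2) radical cross-coupling (photoredox/nickel) of meso 3,4-bis(acetoxymethyl)oxolane-2,5-dicarboxylic acid with two molecules of 4-bromo-2,6-dimethoxyphenyl acetate. Two electrophile-level carbons are joined through an α-oxy radical.
3. Enabling feature: C2 and C5 each lie next to ring oxygen O1, so a carboxylate there gives a stabilized oxolan-2-yl radical. They also lie next to C3/C4, whose two cis CH2O groups cover one face of the oxolane ring, so each aryl enters trans to its neighbour and the two aryls end up cis.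
4. The diacid comes from the commercial exo Diels–Alder adduct of furan and maleic anhydride. Its oxygen-bridged five-membered ring is the oxolane of the target, the anhydride becomes the two cis CH2OH groups, and the cyclohexene ring is a temporary ring cut by RuO4.
5. Ring order: no ring is built in the route. The oxolane is carried from the bicyclic starting material and is freed as a monocycle in step 3; the two aryl rings arrive intact in step 5; a global deacetylation ends the route.

Key step: step 5

Remark: the target is a meso compound, so its stereodescriptors fix relative configuration only; the one chiral intermediate (compound 7) is racemic and its SMILES shows one enantiomer.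

**Route**

Step 1
Reactants: 1 exo-7-oxabicyclo[2.2.1]hept-5-ene-2,3-dicarboxylic anhydride
Product: 2 exo,exo-7-oxabicyclo[2.2.1]hept-5-ene-2,3-diyldimethanol
Conditions: LiAlH4 (2 equiv), THF, 0 °C to rt; then H2O, 15% aq. NaOH, H2O, filtration
Reagents that add atoms: none
Why: LiAlH4 reduction of a cyclic anhydride to the 1,4-diol is reliable at or below room temperature, where the furan adduct should not undergo cycloreversion, and it leaves the four stereocentres of the exo adduct untouched.

Step 2
Reactants: 2 exo,exo-7-oxabicyclo[2.2.1]hept-5-ene-2,3-diyldimethanol
Product: 3 exo,exo-7-oxabicyclo[2.2.1]hept-5-ene-2,3-diylbis(methylene) diacetate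
Conditions: Ac2O (3 equiv), pyridine, DMAP (cat.), CH2Cl2, 0 °C to rt
Reagents that add atoms: acetic anhydride CC(=O)OC(C)=O
Why: DMAP-catalysed O-acetylation of two primary alcohols gives esters that should tolerate RuO4 and the later carbonate base and that leave together with the aryl acetates in the last step; no stereocentre is affected.

Step 3
Reactants: 3 exo,exo-7-oxabicyclo[2.2.1]hept-5-ene-2,3-diylbis(methylene) diacetate
Product: 4 meso-(2R,3S,4R,5S)-3,4-bis(acetoxymethyl)oxolane-2,5-dicarboxylic acid
Conditions: RuCl3·xH2O (3 mol %), NaIO4 (4.5 equiv), EtOAc/MeCN/H2O (2:2:3), 0 °C to rt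
Reagents that add atoms: sodium periodate [Na+].[O-]I(=O)(=O)=O (terminal oxidant, oxygen delivered through RuO4); water O
Why: catalytic RuO4 oxidative cleavage of the strained cis-disubstituted alkene should give the two carboxylic acids directly, turning the bridgehead carbons into C2 and C5 of a monocyclic oxolane with the carboxyl groups cis to each other and trans to the exo CH2OAc groups; no stereocentre is broken.

Step 4
Reactants: 5 4-bromo-2,6-dimethoxyphenol
Product: 6 4-bromo-2,6-dimethoxyphenyl acetate
Conditions: Ac2O (1.5 equiv), Et3N, DMAP (cat.), CH2Cl2, rt
Reagents that add atoms: acetic anhydride CC(=O)OC(C)=O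
Why: DMAP-catalysed acetylation (nucleophilic acyl substitution) of the hindered phenol masks the acidic, easily oxidized OH, places an acceptor para to bromine and gives an ester that leaves in the last step.

Step 5
Reactants: 4 meso-(2R,3S,4R,5S)-3,4-bis(acetoxymethyl)oxolane-2,5-dicarboxylic acid; 6 4-bromo-2,6-dimethoxyphenyl acetate (3 equiv)
Product: 8 meso-[(2R,3S,4R,5S)-2,5-bis(4-acetoxy-3,5-dimethoxyphenyl)oxolane-3,4-diyl]bis(methylene) diacetate, via monoaryl acid 7 (not isolated)
Conditions: Ir[dF(CF3)ppy]2(dtbbpy)PF6 (2 mol %), NiCl2·glyme (20 mol %), 4,4'-di-tert-butyl-2,2'-bipyridine (22 mol %), Cs2CO3 (2.2 equiv), anhydrous degassed DMF, blue LEDs (450 nm), rt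
Reagents that add atoms: none
Why: The photoexcited trivalent iridium complex oxidizes a caesium carboxylate of 4 by single-electron transfer, CO2 is lost, and the resulting oxolan-2-yl radical (stabilized by the ring oxygen) is captured by the divalent aryl nickel bromide formed from 6 and zerovalent nickel; reductive elimination from trivalent nickel then forms the bond from the aryl ipso carbon to C2, the reduced iridium complex returns monovalent nickel to the zerovalent state, and the sequence repeats at C5 of the mono-arylated acid 7. The closest known reaction type is the metallaphotoredox decarboxylative arylation of α-oxy carboxylic acids (oxolane-2-carboxylic acids, and furanosyl acids giving aryl C-nucleosides), applied here twice to one meso diacid, so that two electrophile-level carbons (the acetal-level ring carbon and the C–Br carbon) are united through a radical. No ring is closed in this step. Both new stereocentres (C2 and C5) are set by substrate control: decarboxylation erases the old configuration, and the nickel-bound aryl group is delivered to the ring face opposite to the two cis CH2OAc groups on C3 and C4 (the 1,2-trans preference known for furanosyl radicals), which makes each aryl trans to its neighbour and the two aryls cis to each other. The step needs facial selectivity at two carbons and cross-coupling in preference to protodecarboxylation; the first is secured by the cis CH2OAc pair covering one face, the second by excess 6, whose bromine is para to the acetoxy group (favourable oxidative addition) and whose acetylated ring should be too electron-poor to be oxidized by the photocatalyst.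

Step 6
Reactants: 8 meso-[(2R,3S,4R,5S)-2,5-bis(4-acetoxy-3,5-dimethoxyphenyl)oxolane-3,4-diyl]bis(methylene) diacetate
Product: 9 meso-[(2R,3S,4R,5S)-2,5-bis(4-hydroxy-3,5-dimethoxyphenyl)oxolane-3,4-diyl]dimethanol
Conditions: NH3 (7 M in MeOH), under argon, 0 °C to rt; then concentration
Reagents that add atoms: none
Why: ammonolysis of the two aryl and two primary alkyl acetates (nucleophilic acyl substitution) should free all four hydroxyl groups without acid, so the benzylic ring C–O bonds do not ionize and the diol does not close to the furofuran; the stereocentres are not touched.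

**Compound list**

1 | exo-7-oxabicyclo[2.2.1]hept-5-ene-2,3-dicarboxylic anhydride (meso; exo Diels–Alder adduct of furan and maleic anhydride) | C1=C[C@H]2O[C@@H]1[C@H](C(=O)OC3=O)[C@@H]23 | starting material
2 | exo,exo-7-oxabicyclo[2.2.1]hept-5-ene-2,3-diyldimethanol (meso; both CH2OH on the side of the oxygen bridge) | C1=C[C@H]2O[C@@H]1[C@H](CO)[C@@H]2CO | intermediate
3 | exo,exo-7-oxabicyclo[2.2.1]hept-5-ene-2,3-diylbis(methylene) diacetate (meso) | C1=C[C@H]2O[C@@H]1[C@H](COC(C)=O)[C@@H]2COC(C)=O | intermediate
4 | meso-(2R,3S,4R,5S)-3,4-bis(acetoxymethyl)oxolane-2,5-dicarboxylic acid (carboxyls cis to each other, each trans to the neighbouring CH2OAc) | OC(=O)[C@H]1O[C@@H](C(=O)O)[C@H](COC(C)=O)[C@@H]1COC(C)=O | intermediate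
5 | 4-bromo-2,6-dimethoxyphenol | COc1cc(Br)cc(OC)c1O | starting material
6 | 4-bromo-2,6-dimethoxyphenyl acetate | COc1cc(Br)cc(OC)c1OC(C)=O | intermediate
7 | rac-5-(4-acetoxy-3,5-dimethoxyphenyl)-3,4-bis(acetoxymethyl)oxolane-2-carboxylic acid (aryl trans to its neighbouring CH2OAc, cis to the carboxyl) | COc1cc([C@H]2O[C@@H](C(=O)O)[C@H](COC(C)=O)[C@@H]2COC(C)=O)cc(OC)c1OC(C)=O | intermediate (not isolated)
8 | meso-[(2R,3S,4R,5S)-2,5-bis(4-acetoxy-3,5-dimethoxyphenyl)oxolane-3,4-diyl]bis(methylene) diacetate | COc1cc([C@H]2O[C@@H](c3cc(OC)c(OC(C)=O)c(OC)c3)[C@H](COC(C)=O)[C@@H]2COC(C)=O)cc(OC)c1OC(C)=O | intermediate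
9 | meso-[(2R,3S,4R,5S)-2,5-bis(4-hydroxy-3,5-dimethoxyphenyl)oxolane-3,4-diyl]dimethanol | COc1cc([C@H]2O[C@@H](c3cc(OC)c(O)c(OC)c3)[C@H](CO)[C@@H]2CO)cc(OC)c1O | target

**Step count**

Total steps: 6. Longest linear sequence: 5 steps (steps 1, 2, 3, 5, 6).

**Steps most likely to fail**

Step 5. What may go wrong: the sequence may stall after the first coupling, the oxolanyl radical may be lost to protodecarboxylation, or the facial selectivity of the radical capture may be poor. The fallback replaces the radical coupling by polar oxocarbenium chemistry; it sets out from 4 and returns to the route at 9. Twofold oxidative decarboxylation of 4 with Pb(OAc)4 (pyridine cat., THF, rt) should give 3,4-bis(acetoxymethyl)oxolane-2,5-diyl diacetate F1 as an anomeric mixture, which is of no consequence. Treatment of F1 with 2,6-dimethoxyphenol (2.5 equiv) and BF3·OEt2 in CH2Cl2 at −78 to −30 °C should give, by twofold Friedel–Crafts C-arylation para to the phenol OH, meso-[(2R,3S,4R,5S)-2,5-bis(4-hydroxy-3,5-dimethoxyphenyl)oxolane-3,4-diyl]bis(methylene) diacetate F2. Each cyclic oxocarbenium ion is attacked anti to the neighbouring CH2OAc group, and a cis isomer should equilibrate through reversible ionization of the benzylic C–O bond to the same trans,cis,trans isomer. F2 is then treated with NH3 in MeOH as in step 6 to give 9.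

Step 3. What may go wrong: over-oxidation of the ether α-C–H bonds by RuO4 and loss of the polar diacid to the aqueous phase on isolation. The fallback divides the cleavage into three mild stages; it sets out from 3 and returns at 4. Exo dihydroxylation of 3 (OsO4 cat., N-methylmorpholine N-oxide, acetone/H2O) should give exo,exo-5,6-dihydroxy-7-oxabicyclo[2.2.1]heptane-2,3-diylbis(methylene) diacetate F3. Glycol cleavage with NaIO4 (THF/H2O) should give meso-3,4-bis(acetoxymethyl)oxolane-2,5-dicarbaldehyde F4, handled as its hydrate. Pinnick oxidation (NaClO2, NaH2PO4, 2-methyl-2-butene, t-BuOH/H2O) then gives 4; any epimerization next to the aldehydes is harmless because step 5 erases these centres.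

Step 6. What may go wrong: slow ammonolysis of the two primary acetates, with air oxidation of the liberated syringyl phenolates or base-triggered opening of the oxolane through a quinone methide during the long exposure. The fallback changes from basic solvolysis to hydride reduction of the esters; it sets out from 8 and returns at 9. Treatment of 8 with i-Bu2AlH (10 equiv, CH2Cl2, −78 °C), followed by a work-up with aqueous potassium sodium tartrate (KNaC4H4O6), should give 9 directly. The phenols stay bound as aluminium phenoxides until the buffered work-up, and no new compound is made on the way (F0).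

**Further compounds**

F1 | step 5 | 3,4-bis(acetoxymethyl)oxolane-2,5-diyl diacetate (3,4-cis; anomeric mixture) | CC(=O)OC1OC(OC(C)=O)[C@H](COC(C)=O)[C@@H]1COC(C)=O
F2 | step 5 | meso-[(2R,3S,4R,5S)-2,5-bis(4-hydroxy-3,5-dimethoxyphenyl)oxolane-3,4-diyl]bis(methylene) diacetate | COc1cc([C@H]2O[C@@H](c3cc(OC)c(O)c(OC)c3)[C@H](COC(C)=O)[C@@H]2COC(C)=O)cc(OC)c1O
F3 | step 3 | exo,exo-5,6-dihydroxy-7-oxabicyclo[2.2.1]heptane-2,3-diylbis(methylene) diacetate (all four substituents exo) | O[C@H]1[C@@H](O)[C@H]2O[C@@H]1[C@H](COC(C)=O)[C@@H]2COC(C)=O
F4 | step 3 | meso-3,4-bis(acetoxymethyl)oxolane-2,5-dicarbaldehyde | O=C[C@H]1O[C@@H](C=O)[C@H](COC(C)=O)[C@@H]1COC(C)=O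
F0 | step 6 | none | none
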